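The 14-membered carbocycle (ring A) is cut at C14–C1. The feature exploited is that C1 carries the C15(=C17)–C16 three-carbon branch and adjoins C14H2–C13–O, which is the imprint of a 1,3-dicarbonyl radical adding to a prenyl alkene. In one operation Mn(OAc)3/Cu(OAc)2 converts an open-chain C13 β-keto ester into its C14 radical, closes ring A at C1, creates the C1 stereocentre and leaves the 2-propenyl group from which the seven-membered lactone (ring C) is later made. The precursor already contains the oxolane (ring B), C4, C5, C9 and C12, a C8 ketone, a removable C14 chlorine and a saturated silylethyl ester. Both halves derive from (R)-linalool.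

Key step: step 12

**Numbering and rings.** Cembrane numbering is used.
- Ring A is C1–C14.
- Ring B is the oxolane O/C9–C12.
- Ring C is the lactone C1–C4/O/C16/C15.
- C17 is the lactone methylene, C18 and C20 are the methyls on C4 and C12, and C19 is the methylene on C8.
- The target is 1R,4R,5R,9R,12R,13S. C4 and C12 both map onto C3 of (R)-linalool.

**Remark on the chemistry.**
- C14 is a mixture of epimers from 17 to 26 and is drawn without configuration, because it ends as CH2.
- Hydrazone geometry is left open.
- Compound 15 is drawn in its open form although it equilibrates with a five-membered hemiketal.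
- salen = N,N'-bis(3,5-di-tert-butylsalicylidene)cyclohexane-1,2-diaminate.

**Precursor design.**
- The ester is 2-(trimethylsilyl)ethyl, because an allyl ester would itself be a 5-exo radical acceptor.
- C14 carries chlorine, so the product cannot be oxidised again and the C13 enol cannot close a dihydrofuran onto C15.
- C13 is built from a carboxyl group, so the two ketones are never alike.
- C7 reacts as a hydrazone anion, because a ketone enolate opens epoxides poorly.

Step 1
Reactants: 1 (R)-(−)-linalool
Product: 3 (2R,5R)-furanoid linalool oxide, via (3R,6S)-6,7-epoxylinalool 2 (not isolated)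
Conditions: ent-Shi ketone (L-fructose-derived, 0.3 equiv), Oxone (2KHSO5·KHSO4·K2SO4), K2CO3, Bu4NHSO4, Na2B4O7/Na2EDTA buffer, MeCN–CH2(OMe)2, 0 °C; extraction; CSA (0.1 equiv), CH2Cl2, 0 °C
Reagents that add atoms: potassium peroxymonosulfate (active part of Oxone), [K+].[O-]S(=O)(=O)OO
Why: Shi asymmetric epoxidation: the chiral dioxirane reacts with the electron-rich trisubstituted alkene rather than the vinyl group and, in the L-series, should give the (6S)-epoxide under catalyst control, after which acid-catalysed 5-exo-tet opening by the tertiary hydroxyl inverts that carbon and sets C9 as R, trans to the vinyl group on ring B (the minor pyranoid product of 6-endo opening is removed by chromatography).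

Step 2
Reactants: 3 (2R,5R)-furanoid linalool oxide
Product: 4 (2R,5R)-2-ethenyl-2-methyl-5-(prop-1-en-2-yl)oxolane
Conditions: SOCl2 (1.5 equiv), pyridine, 0 °C
Reagents that add atoms: none
Why: E2 dehydration of the tertiary alcohol with SOCl2/pyridine should take one of the six exposed methyl hydrogens rather than the single hindered C9–H, so the 2-propenyl group forms and C9 keeps its configuration.

Step 3
Reactants: 4 (2R,5R)-2-ethenyl-2-methyl-5-(prop-1-en-2-yl)oxolane
Product: 6 (2R,5R)-5-acetyl-2-methyloxolane-2-carboxylic acid, via keto aldehyde 5 (not isolated)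
Conditions: O3, CH2Cl2–MeOH, −78 °C; Me2S, to rt; evaporation; NaClO2, NaH2PO4, 2-methyl-2-butene, t-BuOH–H2O, rt
Reagents that add atoms: ozone, [O-][O+]=O; sodium chlorite, [Na+].[O-]Cl=O
Why: Ozonolysis with reductive work-up cleaves both terminal alkenes at once to the C8 methyl ketone and the non-enolisable C13 aldehyde, and Pinnick oxidation then converts only the aldehyde into the acid under buffered conditions that leave C9 and C12 alone.

Step 4
Reactants: 6 (2R,5R)-5-acetyl-2-methyloxolane-2-carboxylic acid; 7 Meldrum's acid
Product: 9 2-(trimethylsilyl)ethyl 3-[(2R,5R)-5-acetyl-2-methyloxolan-2-yl]-3-oxopropanoate, via acyl Meldrum's acid 8 (not isolated)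
Conditions: EDC·HCl, DMAP, CH2Cl2, 0 °C to rt; acidic wash; Me3SiCH2CH2OH (3 equiv), toluene, 100 °C
Reagents that add atoms: 2-(trimethylsilyl)ethanol, C[Si](C)(C)CCO
Why: Oikawa–Yonemitsu β-keto ester synthesis: carbodiimide-mediated C-acylation of Meldrum's acid and thermal alcoholysis with loss of acetone and CO2 bring in C14 and a saturated, fluoride-labile ester under neutral conditions, which differentiates C13 from the C8 methyl ketone from the start.

Step 5
Reactants: 9 2-(trimethylsilyl)ethyl 3-[(2R,5R)-5-acetyl-2-methyloxolan-2-yl]-3-oxopropanoate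
Product: 10 C8 N,N-dimethylhydrazone of 9
Conditions: Me2NNH2 (1.2 equiv), AcOH (cat.), 4 Å molecular sieves, CH2Cl2, rt
Reagents that add atoms: 1,1-dimethylhydrazine, CN(C)N
Why: Hydrazone condensation should occur at the open C8 methyl ketone, the C13 carbonyl being shielded by quaternary C12, and it prepares C7 as a strong and regiodefined carbon nucleophile, while any condensation at C13 would be undone by the hydrolysis in step 9.

Step 6
Reactants: 1 (R)-(−)-linalool
Product: 11 (3R)-1,2-epoxylinalool (both C5 epimers)
Conditions: VO(acac)2 (2 mol%), t-BuOOH (1.3 equiv, decane), toluene, 0 °C to rt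
Reagents that add atoms: tert-butyl hydroperoxide, CC(C)(C)OO
Why: Hydroxyl-directed vanadium-catalysed epoxidation delivers oxygen to the allylic vinyl group of linalool and spares the more electron-rich but remote prenyl alkene; C4 comes from the chiral pool, whereas C5 forms with little selectivity because the methyl and homoprenyl groups on C4 differ too little, which step 7 corrects.

Step 7
Reactants: 11 (3R)-1,2-epoxylinalool (both C5 epimers)
Product: 12 (2R,3R)-1,2-epoxylinalool
Conditions: (S,S)-(salen)Co(OAc) (2 mol%), H2O (slight excess over the unwanted epimer), THF, 0 °C to rt; chromatography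
Reagents that add atoms: none
Why: Jacobsen hydrolytic kinetic resolution is catalyst-controlled at the epoxide carbon, so the (S,S)-catalyst should hydrolyse the (2S)-epimer to a polar triol and leave the (2R,3R)-epoxide, which fixes C5 as R.

Step 8
Reactants: 12 (2R,3R)-1,2-epoxylinalool
Product: 13 trimethylsilyl ether of 12
Conditions: N-(trimethylsilyl)imidazole (1.5 equiv), CH2Cl2, rt
Reagents that add atoms: N-(trimethylsilyl)imidazole, C[Si](C)(C)n1ccnc1
Why: Silylation with this strong, acid-free silyl donor caps the tertiary alcohol, which excludes Payne rearrangement of an alkoxide in step 9 and needs no separate removal.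

Step 9
Reactants: 10 C8 N,N-dimethylhydrazone of 9; 13 trimethylsilyl ether of 12
Product: 15 seco 4,5-dihydroxy keto ester, via coupled hydrazone 14 (not isolated)
Conditions: LDA (LiN(iPr)2, 2.2 equiv), THF, −78 to 0 °C; 13, 0 °C to rt; saturated aq. oxalic acid, Et2O, rt
Reagents that add atoms: water, O
Why: Two equivalents of base give the C14 enolate (self-protection of the keto ester) and the kinetic C7 aza-enolate, which opens the epoxide by SN2 attack at terminal C6 (Corey–Enders hydrazone alkylation) so that C5 keeps its configuration, and two-phase oxalic acid then hydrolyses hydrazone and silyl ether without epimerising C9.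

Step 10
Reactants: 15 seco 4,5-dihydroxy keto ester
Product: 16 seco C5 acetate
Conditions: Ac2O (1.5 equiv), pyridine, DMAP (5 mol%), CH2Cl2, 0 °C to rt
Reagents that add atoms: acetic anhydride, CC(=O)OC(C)=O
Why: DMAP-catalysed acylation takes the secondary C5 alcohol, drawn from the open form of the hydroxy ketone, and leaves the tertiary C4 alcohol free for the later lactone.

Step 11
Reactants: 16 seco C5 acetate
Product: 17 seco 14-chloro β-keto ester (precursor of the key step)
Conditions: NCS (1.05 equiv), Mg(ClO4)2 (0.3 equiv), MeCN, 0 °C to rt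
Reagents that add atoms: N-chlorosuccinimide, O=C1CCC(=O)N1Cl
Why: Lewis-acid-catalysed electrophilic α-chlorination works because the magnesium chelate of the keto ester is far more nucleophilic than the prenyl alkene, so one equivalent of NCS should give the monochloride as C14 epimers of no consequence.

Step 12
Reactants: 17 seco 14-chloro β-keto ester
Product: 18 14-chloro macrocyclic keto ester bearing the C1 2-propenyl group (1S,4R,5R,9R,12R; the descriptor 1S reflects the priority of the chlorinated C14 and is the spatial arrangement of 1R in the target)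
Conditions: Mn(OAc)3·2H2O (2.5 equiv), Cu(OAc)2·H2O (1.0 equiv), degassed AcOH, 50 °C, 17 added by syringe pump over 12 h (final about 2 mM)
Reagents that add atoms: none
Why: Mn(OAc)3 takes one electron from the manganese enolate of 17 and gives the electrophilic, fully substituted C14 radical, which adds to C1, the less substituted end of the electron-rich C1=C15 bond; Cu(OAc)2 then traps the tertiary C15 radical as an alkylcopper species that loses a methyl hydrogen by syn elimination, giving the 2-propenyl group, and the monovalent copper is re-oxidised by the second equivalent of Mn(OAc)3. The closest known reaction type is the Mn(OAc)3/Cu(OAc)2 oxidative free-radical cyclisation of unsaturated α-chloro β-keto esters, routine for five- to eight-membered rings, together with the rarer Mn(OAc)3 macrocyclisations of tethered 3-oxo esters. Ring A closes in the 14-exo-trig mode (C15 stays outside the new ring), so 17 is fed slowly into the oxidants to keep it dilute and suppress intermolecular addition. C1 is the one lasting new stereocentre and is under substrate control only: ring B (trans-2,5) and the C4/C5 pair limit the folds of the chain, and the fold that keeps the C15 terminus on the outside of the ring and away from the C18 methyl should expose the alkene face that leads to the configuration drawn, whereas C14 forms as a mixture that steps 16 and 18 erase. The step needs the C14 radical to meet only the prenyl alkene and the product to be inert, which the substrate secures because C8 is a ketone and the ester is saturated, and because the chlorine blocks re-oxidation of 18 and removes the C14–H through which the C13 enol would capture C15 as a dihydrofuran. Regiochemistry is intrinsic, since attack at C1 gives the tertiary radical and the copper elimination prefers the six unhindered methyl hydrogens over C1–H.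

Step 13
Reactants: 18 14-chloro macrocyclic keto ester
Product: 20 C16 enal, via C16 allylic alcohol 19 (not isolated)
Conditions: SeO2 (0.5 equiv), t-BuOOH (3 equiv), CH2Cl2, rt; then MnO2 (excess), rt
Reagents that add atoms: selenium dioxide, O=[Se]=O; tert-butyl hydroperoxide, CC(C)(C)OO
Why: Selenium dioxide allylic oxidation (ene reaction, then [2,3]-sigmatropic shift) meets only one alkene and should attack its methyl group because C1–H is buried beside quaternary C14, MnO2 brings the alcohol/aldehyde mixture to the single enal, and the chlorine keeps C14 safe from oxidation.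

Step 14
Reactants: 20 C16 enal
Product: 21 C16 acrylic acid
Conditions: NaClO2, NaH2PO4, 2-methyl-2-butene, t-BuOH–H2O, rt
Reagents that add atoms: sodium chlorite, [Na+].[O-]Cl=O
Why: Pinnick oxidation converts the α-substituted acrolein into the acrylic acid without touching the alkene, the ketones or the tertiary alcohol, 2-methyl-2-butene scavenging the hypochlorous acid.

Step 15
Reactants: 21 C16 acrylic acid
Product: 23 ring C lactone (14-chloro), via mixed anhydride 22 (not isolated)
Conditions: 2-methyl-6-nitrobenzoic anhydride (1.5 equiv), DMAP (4 equiv), CH2Cl2, slow addition of 21, rt to 40 °C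
Reagents that add atoms: none
Why: Shiina lactonisation activates C16 as a mixed anhydride and DMAP passes the acyl group to C4–OH, the only free hydroxyl, in a seven-membered closure that breaks no bond at C4 and so retains its configuration.

Step 16
Reactants: 23 ring C lactone (14-chloro)
Product: 24 dechlorinated lactone β-keto ester
Conditions: Zn dust (10 equiv), AcOH–THF (1:4), 0 °C to rt
Reagents that add atoms: none
Why: Reductive dehalogenation of an α-halo 1,3-dicarbonyl compound by zinc is fast at or below room temperature, well before the α-alkoxy ketones or the acrylate could be reduced, and frees C14–H only after all oxidations are over.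

Step 17
Reactants: 24 dechlorinated lactone β-keto ester
Product: 25 C8 methylene lactone β-keto ester
Conditions: Zn/CH2Br2/TiCl4 (pre-formed in THF, aged at 5 °C), CH2Cl2, 0 °C to rt; aq. NaHCO3
Reagents that add atoms: dibromomethane, BrCBr
Why: Lombardo–Takai methylenation with the non-basic gem-dizinc/titanium reagent converts the accessible C8 ketone into the C8=C19 methylene without epimerising C9 and without touching esters or lactone, while C13 is shielded by quaternary C12, tertiary C14 and metal chelation of the keto ester.

Step 18
Reactants: 25 C8 methylene lactone β-keto ester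
Product: 27 C13 ketone, via β-keto acid 26 (not isolated)
Conditions: Bu4NF/AcOH (1:1, 3 equiv), THF, rt to 40 °C
Reagents that add atoms: none
Why: Fluoride-induced fragmentation of the 2-(trimethylsilyl)ethyl ester releases the β-keto acid, which decarboxylates through its cyclic transition state, the acetic acid buffer protecting acetate, lactone and C9, and C14 becomes CH2 so that its epimers converge.

Step 19
Reactants: 27 C13 ketone
Product: 28 (13S)-alcohol
Conditions: Zn(BH4)2, Et2O–CH2Cl2, −40 to −20 °C
Reagents that add atoms: none
Why: Chelation-controlled (Cram chelate) reduction: zinc ties the C13 carbonyl to the ring B oxygen and hydride should come from the convex face of this bicyclic chelate, past the C20 methyl and away from the C11 methylene, which gives the 13S alcohol, while the mild reagent leaves acrylate, acetate and alkenes alone.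

Step 20
Reactants: 28 (13S)-alcohol
Product: 29 CNP0133628.2
Conditions: Ac2O, Et3N, DMAP (cat.), CH2Cl2, rt
Reagents that add atoms: acetic anhydride, CC(=O)OC(C)=O
Why: DMAP-catalysed acetylation of the only free hydroxyl completes the target with retention at C13.

Compound list
1 | (R)-(−)-linalool, (3R)-3,7-dimethylocta-1,6-dien-3-ol | C=C[C@](C)(O)CCC=C(C)C | starting material
2 | (3R,6S)-6,7-epoxylinalool | C=C[C@](C)(O)CC[C@@H]1OC1(C)C | intermediate
3 | (2R,5R)-furanoid linalool oxide, 2-[(2R,5R)-5-ethenyl-5-methyloxolan-2-yl]propan-2-ol (vinyl and hydroxyisopropyl trans) | C=C[C@@]1(C)CC[C@@H](O1)C(C)(C)O | intermediate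
4 | (2R,5R)-2-ethenyl-2-methyl-5-(prop-1-en-2-yl)oxolane | C=C[C@@]1(C)CC[C@@H](O1)C(C)=C | intermediate
5 | (2R,5R)-5-acetyl-2-methyloxolane-2-carbaldehyde | O=C[C@@]1(C)CC[C@@H](O1)C(C)=O | intermediate
6 | (2R,5R)-5-acetyl-2-methyloxolane-2-carboxylic acid | OC(=O)[C@@]1(C)CC[C@@H](O1)C(C)=O | intermediate
7 | Meldrum's acid, 2,2-dimethyl-1,3-dioxane-4,6-dione | CC1(C)OC(=O)CC(=O)O1 | starting material
8 | 5-[(2R,5R)-5-acetyl-2-methyloxolane-2-carbonyl] Meldrum's acid | O=C1OC(C)(C)OC(=O)C1C(=O)[C@@]1(C)CC[C@@H](O1)C(C)=O | intermediate
9 | 2-(trimethylsilyl)ethyl 3-[(2R,5R)-5-acetyl-2-methyloxolan-2-yl]-3-oxopropanoate | C[Si](C)(C)CCOC(=O)CC(=O)[C@@]1(C)CC[C@@H](O1)C(C)=O | intermediate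
10 | C8 N,N-dimethylhydrazone of 9 | C[Si](C)(C)CCOC(=O)CC(=O)[C@@]1(C)CC[C@@H](O1)C(C)=NN(C)C | intermediate
11 | (3R)-1,2-epoxylinalool, (2R)-6-methyl-2-(oxiran-2-yl)hept-5-en-2-ol, both epimers at the oxirane carbon | O[C@](C1CO1)(C)CCC=C(C)C | intermediate
12 | (2R,3R)-1,2-epoxylinalool, (2R)-6-methyl-2-[(2R)-oxiran-2-yl]hept-5-en-2-ol (4R,5R in cembrane numbering) | O[C@]([C@H]1CO1)(C)CCC=C(C)C | intermediate
13 | trimethylsilyl ether of 12 | C[Si](C)(C)O[C@]([C@H]1CO1)(C)CCC=C(C)C | intermediate
14 | coupled hydrazone: C6–C7 joined, C5–OH, C4–OSiMe3, C8 dimethylhydrazone (4R,5R,9R,12R) | C[Si](C)(C)O[C@]([C@H](O)CCC(=NN(C)C)[C@H]1CC[C@@](C)(O1)C(=O)CC(=O)OCC[Si](C)(C)C)(C)CCC=C(C)C | intermediate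
15 | seco 4,5-dihydroxy C8 ketone C13 β-keto 2-(trimethylsilyl)ethyl ester (4R,5R,9R,12R) | O[C@]([C@H](O)CCC(=O)[C@H]1CC[C@@](C)(O1)C(=O)CC(=O)OCC[Si](C)(C)C)(C)CCC=C(C)C | intermediate
16 | seco C5 acetate (4R,5R,9R,12R) | O[C@]([C@H](OC(C)=O)CCC(=O)[C@H]1CC[C@@](C)(O1)C(=O)CC(=O)OCC[Si](C)(C)C)(C)CCC=C(C)C | intermediate
17 | seco 14-chloro β-keto ester bearing the terminal prenyl group and the C8 ketone (4R,5R,9R,12R; C14 epimers) | O[C@]([C@H](OC(C)=O)CCC(=O)[C@H]1CC[C@@](C)(O1)C(=O)C(Cl)C(=O)OCC[Si](C)(C)C)(C)CCC=C(C)C | intermediate
18 | 14-membered 14-chloro C13 keto ester bearing the C1 2-propenyl group (1S,4R,5R,9R,12R; C14 epimers) | O[C@]2(C)CC[C@@H](C(C)=C)C(Cl)(C(=O)OCC[Si](C)(C)C)C(=O)[C@@]1(C)CC[C@@H](O1)C(=O)CC[C@H]2OC(C)=O | intermediate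
19 | C16 allylic alcohol of 18 | O[C@]2(C)CC[C@@H](C(=C)CO)C(Cl)(C(=O)OCC[Si](C)(C)C)C(=O)[C@@]1(C)CC[C@@H](O1)C(=O)CC[C@H]2OC(C)=O | intermediate
20 | C16 enal | O[C@]2(C)CC[C@@H](C(=C)C=O)C(Cl)(C(=O)OCC[Si](C)(C)C)C(=O)[C@@]1(C)CC[C@@H](O1)C(=O)CC[C@H]2OC(C)=O | intermediate
21 | C16 acrylic acid | O[C@]2(C)CC[C@@H](C(=C)C(=O)O)C(Cl)(C(=O)OCC[Si](C)(C)C)C(=O)[C@@]1(C)CC[C@@H](O1)C(=O)CC[C@H]2OC(C)=O | intermediate
22 | mixed anhydride of 21 and 2-methyl-6-nitrobenzoic acid | O[C@]2(C)CC[C@@H](C(=C)C(=O)OC(=O)c3c(C)cccc3[N+](=O)[O-])C(Cl)(C(=O)OCC[Si](C)(C)C)C(=O)[C@@]1(C)CC[C@@H](O1)C(=O)CC[C@H]2OC(C)=O | intermediate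
23 | 16,4-lactone (ring C closed), 14-chloro, C8 and C13 ketones | C=C1C(=O)O[C@]2(C)CC[C@@H]1C(Cl)(C(=O)OCC[Si](C)(C)C)C(=O)[C@@]1(C)CC[C@@H](O1)C(=O)CC[C@H]2OC(C)=O | intermediate
24 | dechlorinated lactone β-keto ester (1R,4R,5R,9R,12R; C14 epimers) | C=C1C(=O)O[C@]2(C)CC[C@@H]1C(C(=O)OCC[Si](C)(C)C)C(=O)[C@@]1(C)CC[C@@H](O1)C(=O)CC[C@H]2OC(C)=O | intermediate
25 | C8 methylene lactone β-keto ester | C=C1C(=O)O[C@]2(C)CC[C@@H]1C(C(=O)OCC[Si](C)(C)C)C(=O)[C@@]1(C)CC[C@@H](O1)C(=C)CC[C@H]2OC(C)=O | intermediate
26 | β-keto acid from 25 | C=C1C(=O)O[C@]2(C)CC[C@@H]1C(C(=O)O)C(=O)[C@@]1(C)CC[C@@H](O1)C(=C)CC[C@H]2OC(C)=O | intermediate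
27 | C13 ketone (1R,4R,5R,9R,12R) | C=C1C(=O)O[C@]2(C)CC[C@@H]1CC(=O)[C@@]1(C)CC[C@@H](O1)C(=C)CC[C@H]2OC(C)=O | intermediate
28 | (13S)-alcohol | C=C1C(=O)O[C@]2(C)CC[C@@H]1C[C@H](O)[C@@]1(C)CC[C@@H](O1)C(=C)CC[C@H]2OC(C)=O | intermediate
29 | CNP0133628.2, (1R,4R,5R,9R,12R,13S)-5,13-diacetoxy-9,12-epoxycembra-8(19),15(17)-dien-16,4-olide | C=C1C(=O)O[C@]2(C)CC[C@@H]1C[C@H](OC(C)=O)[C@@]1(C)CC[C@@H](O1)C(=C)CC[C@H]2OC(C)=O | target

Total step count: 20. Longest linear sequence: 17 (steps 1–5 and 9–20). Steps 6–8 form the second branch.

Steps most likely to fail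

Step 12, ring closure.
- What may go wrong: slow closure of the large ring may let intermolecular addition and oligomerisation win. Over-oxidation at C15 may be followed by capture by the C4 hydroxyl or the ester carbonyl. Facial selectivity at C1 may be poor.
- Fallback, from 17 back to 18: the radical is generated and terminated without an external oxidant. A second chlorination of 17 (NCS, Mg(ClO4)2, MeCN) gives the 14,14-dichloro keto ester F1.
- CuCl with tris(2-pyridylmethyl)amine (30 mol%) in 1,2-dichloroethane at 80 °C and high dilution then runs a Kharasch-type atom-transfer macrocyclisation, a reaction type with precedent for medium and large rings.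
- Here C15 is capped by chlorine transfer from divalent copper instead of being oxidised, which gives the 14,15-dichloro macrocycle F2.
- DBU in toluene removes hydrogen chloride from the tertiary chloride through a methyl hydrogen and rejoins the route at 18.

Step 15, lactonisation.
- What may go wrong: acyl transfer to the hindered tertiary hydroxyl may be sluggish, giving time for conjugate addition of DMAP to the acrylate, for intermolecular acylation, or for base-induced loss of hydrogen chloride across C14–C1.
- Fallback, from 21 back to 23: activation is moved from nucleophilic catalysis under base to acid catalysis (Kita–Trost method).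
- Ethoxyacetylene and [RuCl2(p-cymene)]2 (2 mol%) in toluene convert 21 into the 1-ethoxyvinyl ester F3.
- Catalytic CSA in dilute 1,2-dichloroethane at 50 °C then closes ring C with release of a neutral ester and rejoins the route at 23.

Step 19, C13 reduction.
- What may go wrong: facial selectivity may be poor or reversed if the conformation of ring A overrides the zinc chelate, or hydride may add slowly in the conjugate sense to the acrylate.
- Fallback, from 27 back to 28: substrate control is replaced by reagent control with (−)-B-chlorodiisopinocampheylborane in THF at rt.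
- This reagent distinguishes the tertiary C12 side from the C14 methylene side, should deliver the S alcohol, and carries no B–H bond that could hydroborate the alkenes. Work-up is with diethanolamine.
- This fallback makes no new compound (F0).

Further compounds
F1 | step 12 | seco 14,14-dichloro β-keto ester (4R,5R,9R,12R) | O[C@]([C@H](OC(C)=O)CCC(=O)[C@H]1CC[C@@](C)(O1)C(=O)C(Cl)(Cl)C(=O)OCC[Si](C)(C)C)(C)CCC=C(C)C
F2 | step 12 | 14,15-dichloro macrocycle (ring A closed, C1 bearing a 2-chloropropan-2-yl group; C14 epimers) | O[C@]2(C)CC[C@@H](C(C)(C)Cl)C(Cl)(C(=O)OCC[Si](C)(C)C)C(=O)[C@@]1(C)CC[C@@H](O1)C(=O)CC[C@H]2OC(C)=O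
F3 | step 15 | 1-ethoxyvinyl ester of 21 | O[C@]2(C)CC[C@@H](C(=C)C(=O)OC(=C)OCC)C(Cl)(C(=O)OCC[Si](C)(C)C)C(=O)[C@@]1(C)CC[C@@H](O1)C(=O)CC[C@H]2OC(C)=O
F0 | step 19 | none | none
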